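**Retrosynthetic overview**

1. The target is a trans-fused daucane (C1 = methyl-bearing ring-fusion carbon, C2–C4 = five-membered ring, C5 = ring-fusion CH, C6–C10 = seven-membered ring). The endgame starts from a bicyclic 6,10-dione: C2 acetate, hydroxyl-directed reduction and anisoylation at C6, C8=C9 dehydrogenation, 1,2-reduction at C10.
2. Key disconnection: C1–C5 and C8–C9 together, by an intramolecular (4+3) cycloaddition of an acyclic epoxy enol silane (C9=C10(OSi), epoxide C1–C2) with a tethered (Z)-2-silyloxydiene (C5=C6(OSi)–C7=C8). The five-membered ring closes with the first bond and the seven-membered ring with the second, both in this one step.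
3. Enabling feature: in the seven-membered ring the C10 oxygen sits next to the quaternary C1, whose neighbour C2 in the five-membered ring carries oxygen (a β-oxy ketone with a quaternary α-carbon, the array an epoxy enol silane delivers). C6 carries oxygen (a 2-oxydiene C5–C8), and C2–C3–C4 is a three-atom tether between the two π-systems.
4. Acyclic precursor: a (Z)-alkenyllithium from (S)-but-3-yn-2-ol opens a 2,2-disubstituted epoxide made from (S)-2-hydroxy-3-methylbutanoic acid (C4 set by enolate alkylation with self-regeneration of the stereocentre). Hydroxyl-directed epoxidation, chain extension at C6 and double enol silylation follow.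
5. Stereochemical relay: two purchased centres. The carbinol directs the C1–C2 epoxide; the epoxide sets C1 by inversion and, with the enol-silane geometry, the trans fusion at C5; the C4 hydroxyl then directs C6 and the C1 methyl directs C10.

Key step: step 15

Remark: the target is read as the 1β-methyl, 2α-acetoxy, 4β-hydroxy, 5α-H, 6α-(4-methoxybenzoyloxy), 10β-hydroxy dauc-8-ene (β = face of the C1 methyl group); the same carbon numbers are used for the corresponding atoms of the acyclic intermediates.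

**Route**

Step 1
Reactants: 1 (2S)-2-hydroxy-3-methylbutanoic acid
Product: 2 (2S,5S)-2-tert-butyl-5-(propan-2-yl)-1,3-dioxolan-4-one
Conditions: pivalaldehyde, TsOH·H2O (cat.), H2SO4 (cat.), pentane, reflux, water separator; recrystallisation
Reagents that add atoms: pivalaldehyde, CC(C)(C)C=O
Why: Acid-catalysed acetalisation under water removal should give the cis-dioxolanone as the thermodynamically favoured, crystallisable isomer, so the acetal carbon stores the configuration of the hydroxy acid.

Step 2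
Reactants: 2 (2S,5S)-2-tert-butyl-5-(propan-2-yl)-1,3-dioxolan-4-one
Product: 4 (2S,5S)-2-tert-butyl-5-(propan-2-yl)-5-(prop-2-en-1-yl)-1,3-dioxolan-4-one, via lithium enolate 3 (not isolated)
Conditions: LiN(iPr)2, THF, −78 °C; allyl bromide, −78 → −20 °C
Reagents that add atoms: allyl bromide, C=CCBr
Why: Enolate alkylation with self-regeneration of the stereocentre: the planar enolate 3 should be attacked by allyl bromide anti to the tert-butyl group, which sets the fully substituted carbinol carbon (future C4) with overall retention.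

Step 3
Reactants: 4 (2S,5S)-2-tert-butyl-5-(propan-2-yl)-5-(prop-2-en-1-yl)-1,3-dioxolan-4-one
Product: 5 (2S)-2-(propan-2-yl)pent-4-ene-1,2-diol
Conditions: LiAlH4, THF, 0 °C → rt
Reagents that add atoms: none
Why: Hydride reduction of the lactone-type acetal should release the 1,2-diol without touching the tertiary stereocentre.

Step 4
Reactants: 5 (2S)-2-(propan-2-yl)pent-4-ene-1,2-diol
Product: 7 (2S)-2-(propan-2-yl)-2-(prop-2-en-1-yl)oxirane, via primary tosylate 6 (not isolated)
Conditions: NaH, 1-(4-toluenesulfonyl)imidazole, THF, 0 °C → rt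
Reagents that add atoms: none
Why: Selective sulfonylation of the primary alkoxide followed by intramolecular Williamson displacement (3-exo-tet) should close the epoxide; the C–O bond of the tertiary centre is not broken, so its configuration is kept.

Step 5
Reactants: 8 (2S)-but-3-yn-2-ol
Product: 10 (2S,3Z)-4-iodo-3-methylbut-3-en-2-ol, via alkenylmagnesium chelate 9 (not isolated)
Conditions: MeMgBr (2.5 equiv), CuI (10 mol %), THF, −10 °C → rt; I2, −78 → 0 °C
Reagents that add atoms: methylmagnesium bromide, C[Mg]Br; iodine, II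
Why: Copper-catalysed anti-carbomagnesiation of the propargylic alkoxide places the methyl group on the internal carbon and the magnesium cis to the carbinol carbon in chelate 9, and iodinolysis with retention should give the (Z)-iodide; the carbinol centre is untouched.

Step 6
Reactants: 10 (2S,3Z)-4-iodo-3-methylbut-3-en-2-ol
Product: 11 1-({[(2S,3Z)-4-iodo-3-methylbut-3-en-2-yl]oxy}methyl)-4-methoxybenzene
Conditions: NaH, 4-methoxybenzyl chloride, Bu4NI (cat.), THF/DMF, 0 °C → rt
Reagents that add atoms: 4-methoxybenzyl chloride, COc1ccc(CCl)cc1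
Why: Williamson etherification protects the allylic alcohol as a 4-methoxybenzyl ether that tolerates the organolithium chemistry of step 7.

Step 7
Reactants: 11 1-({[(2S,3Z)-4-iodo-3-methylbut-3-en-2-yl]oxy}methyl)-4-methoxybenzene; 7 (2S)-2-(propan-2-yl)-2-(prop-2-en-1-yl)oxirane
Product: 13 (4R,6Z,8S)-8-[(4-methoxyphenyl)methoxy]-7-methyl-4-(propan-2-yl)nona-1,6-dien-4-ol, via alkenyllithium 12 (not isolated)
Conditions: 11, t-BuLi (2 equiv), Et2O, −78 °C; then 7, BF3·OEt2, −78 °C
Reagents that add atoms: none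
Why: Iodine–lithium exchange proceeds with retention of the alkene geometry, and the BF3-activated epoxide should be opened by SN2 attack of the alkenyllithium at its CH2 terminus, joining the two fragments without touching either stereocentre.

Step 8
Reactants: 13 (4R,6Z,8S)-8-[(4-methoxyphenyl)methoxy]-7-methyl-4-(propan-2-yl)nona-1,6-dien-4-ol
Product: 14 triethyl{[(4R,6Z,8S)-8-[(4-methoxyphenyl)methoxy]-7-methyl-4-(propan-2-yl)nona-1,6-dien-4-yl]oxy}silane
Conditions: TESOTf, 2,6-lutidine, CH2Cl2, −78 → 0 °C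
Reagents that add atoms: triethylsilyl trifluoromethanesulfonate, CC[Si](CC)(CC)OS(=O)(=O)C(F)(F)F
Why: Silyl triflate silylation of the hindered tertiary alcohol masks it against participation in the later epoxide chemistry.

Step 9
Reactants: 14 triethyl{[(4R,6Z,8S)-8-[(4-methoxyphenyl)methoxy]-7-methyl-4-(propan-2-yl)nona-1,6-dien-4-yl]oxy}silane
Product: 15 (2S,3Z,6R)-3-methyl-6-(propan-2-yl)-6-[(triethylsilyl)oxy]nona-3,8-dien-2-ol
Conditions: DDQ, CH2Cl2/pH 7 buffer, 0 °C
Reagents that add atoms: none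
Why: Oxidative cleavage of the 4-methoxybenzyl ether by DDQ should free the allylic alcohol while the triethylsilyl ether and both alkenes stay intact.

Step 10
Reactants: 15 (2S,3Z,6R)-3-methyl-6-(propan-2-yl)-6-[(triethylsilyl)oxy]nona-3,8-dien-2-ol
Product: 16 (1S)-1-[(2R,3S)-2-methyl-3-{(2R)-2-(propan-2-yl)-2-[(triethylsilyl)oxy]pent-4-en-1-yl}oxiran-2-yl]ethan-1-ol
Conditions: mCPBA, NaHCO3, CH2Cl2, −20 → 0 °C
Reagents that add atoms: 3-chloroperoxybenzoic acid, OOC(=O)c1cccc(Cl)c1
Why: Hydroxyl-directed peracid epoxidation: allylic 1,3-strain with the cis alkyl chain holds the carbinol hydrogen in the alkene plane, so the hydrogen-bonded peracid should add to the face that gives the threo epoxy alcohol (epoxide carbons = future C1 and C2), and the unactivated terminal alkene reacts far more slowly.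

Step 11
Reactants: 16 (1S)-1-[(2R,3S)-2-methyl-3-{(2R)-2-(propan-2-yl)-2-[(triethylsilyl)oxy]pent-4-en-1-yl}oxiran-2-yl]ethan-1-ol
Product: 18 (3S)-3-{[(2S,3R)-3-[(1S)-1-hydroxyethyl]-3-methyloxiran-2-yl]methyl}-4-methyl-3-[(triethylsilyl)oxy]pentanal, via ozonide 17 (not isolated)
Conditions: O3, CH2Cl2, −78 °C; PPh3, −78 °C → rt
Reagents that add atoms: ozone, [O-][O+]=O
Why: Ozonolysis with reductive work-up cleaves the only remaining alkene to the aldehyde (future C6).

Step 12
Reactants: 18 (3S)-3-{[(2S,3R)-3-[(1S)-1-hydroxyethyl]-3-methyloxiran-2-yl]methyl}-4-methyl-3-[(triethylsilyl)oxy]pentanal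
Product: 19 (2E,4RS,6R)-6-{[(2S,3R)-3-[(1S)-1-hydroxyethyl]-3-methyloxiran-2-yl]methyl}-7-methyl-6-[(triethylsilyl)oxy]oct-2-en-4-ol
Conditions: (E)-prop-1-enyllithium (2.5 equiv; from (E)-1-bromoprop-1-ene, t-BuLi, Et2O, −78 °C), THF, −78 °C
Reagents that add atoms: (E)-prop-1-enyllithium, C/C=C/[Li] (made from (E)-1-bromoprop-1-ene, C/C=C/Br)
Why: 1,2-Addition of the alkenyllithium (geometry retained from the bromide) to the aldehyde should give the allylic alcohol as an epimer mixture of no consequence, because this carbinol is oxidised in step 13; the first equivalent is consumed by the free hydroxyl.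

Step 13
Reactants: 19 (2E,4RS,6R)-6-{[(2S,3R)-3-[(1S)-1-hydroxyethyl]-3-methyloxiran-2-yl]methyl}-7-methyl-6-[(triethylsilyl)oxy]oct-2-en-4-ol
Product: 20 (2E,6S)-6-{[(2S,3S)-3-acetyl-3-methyloxiran-2-yl]methyl}-7-methyl-6-[(triethylsilyl)oxy]oct-2-en-4-one
Conditions: Dess–Martin periodinane, NaHCO3, CH2Cl2, 0 °C → rt
Reagents that add atoms: none
Why: Dess–Martin oxidation under buffered conditions should convert both secondary alcohols into ketones without opening the epoxide or eliminating the β-silyloxy group.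

Step 14
Reactants: 20 (2E,6S)-6-{[(2S,3S)-3-acetyl-3-methyloxiran-2-yl]methyl}-7-methyl-6-[(triethylsilyl)oxy]oct-2-en-4-one
Product: 21 (2E,4Z,6R)-7-methyl-6-{[(2S,3S)-3-methyl-3-{1-[(triethylsilyl)oxy]ethenyl}oxiran-2-yl]methyl}-4,6-bis[(triethylsilyl)oxy]octa-2,4-diene
Conditions: TESOTf (2.4 equiv), Et3N, CH2Cl2, −78 → −20 °C
Reagents that add atoms: triethylsilyl trifluoromethanesulfonate, CC[Si](CC)(CC)OS(=O)(=O)C(F)(F)F
Why: Soft enolisation (silyl triflate and amine) should convert the methyl ketone into the terminal enol silane and the enone, by deprotonation at its saturated α' carbon, into the cross-conjugated 2-silyloxydiene, whose (Z) geometry (tertiary carbon trans to the propenyl group) is the one free of allylic strain.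

Step 15
Reactants: 21 (2E,4Z,6R)-7-methyl-6-{[(2S,3S)-3-methyl-3-{1-[(triethylsilyl)oxy]ethenyl}oxiran-2-yl]methyl}-4,6-bis[(triethylsilyl)oxy]octa-2,4-diene
Product: 22 2α,4β,6-tris(triethylsilyloxy)-5αH,8αH-dauc-6-en-10-one
Conditions: TESOTf (15 mol %), CH2Cl2, −78 °C; Et3N quench
Reagents that add atoms: none
Why: Proposed new method: the silyl triflate silylates the epoxide oxygen, the nucleophilic terminus C5 of the tethered (Z)-2-silyloxydiene opens the C1–O bond at the tertiary, enol-silane-stabilised carbon (first bond C1–C5), the resulting silyloxyallyl cation C6–C7–C8 is captured at C8 by the enol-silane carbon C9 (second bond C8–C9), and the silyl group then passes from the C10 oxygen to the C2 oxygen with release of the catalyst; the closest known reaction type is the silyl-triflate-catalysed intramolecular (4+3) cycloaddition of epoxy enol silanes with tethered furans, extended here to a tethered acyclic 2-silyloxydiene, so that the first bond is a Mukaiyama-type epoxide alkylation and the second a Mukaiyama–Michael closure. The five-membered ring closes by backside attack of C5 on C1 with the C2–C3–C4 tether inside the ring (5-endo opening of the epoxide), and the seven-membered ring closes as the second bond of the (4+3) event through an extended, chair-like arrangement of the allyl and diene units. C1 is set by inversion at the epoxide carbon, so its methyl group ends trans to the C2 oxygen, which is carried over unchanged from the epoxide. C5 is set by the diene face that reaches C1: with the (Z)-enol silane (C4 in the outside position) the extended arrangement gives the trans ring fusion and places the dienyl unit anti to the C4 isopropyl group and to the silyloxyvinyl group on C1, whereas the compact arrangement that would give the cis fusion stacks the two triethylsilyloxy groups on each other. C8 arises from suprafacial addition to the (E)-propenyl terminus and is removed again in step 20. The step needs C1–C5 bonding before C8–C9 bonding, seven- rather than five-membered capture of the allyl cation, and the trans fusion; the polarity match (nucleophilic C5 with electrophilic C1, electrophilic C8 with nucleophilic C9) should secure the first two and the silyloxy and isopropyl sterics the third.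

Step 16
Reactants: 22 2α,4β,6-tris(triethylsilyloxy)-5αH,8αH-dauc-6-en-10-one
Product: 23 2α,4β-dihydroxy-5αH,8αH-daucane-6,10-dione
Conditions: HF·pyridine, pyridine, THF, 0 °C → rt
Reagents that add atoms: none
Why: Fluoride-mediated desilylation should cleave the two silyl ethers and protonate the enol silane at C7, unveiling the 6,10-diketone without epimerising C5 under the buffered conditions.

Step 17
Reactants: 23 2α,4β-dihydroxy-5αH,8αH-daucane-6,10-dione
Product: 24 2α-acetoxy-4β-hydroxy-5αH,8αH-daucane-6,10-dione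
Conditions: Ac2O, pyridine, DMAP (cat.), CH2Cl2, 0 °C
Reagents that add atoms: acetic anhydride, CC(=O)OC(C)=O
Why: DMAP-catalysed acylation should esterify the secondary C2 hydroxyl selectively because the tertiary C4 hydroxyl reacts far more slowly.

Step 18
Reactants: 24 2α-acetoxy-4β-hydroxy-5αH,8αH-daucane-6,10-dione
Product: 25 2α-acetoxy-4β,6α-dihydroxy-5αH,8αH-daucan-10-one
Conditions: Me4NBH(OAc)3, MeCN/AcOH, −30 → −10 °C
Reagents that add atoms: none
Why: Evans–Saksena reduction: the triacetoxyborohydride bound to the C4 hydroxyl should deliver hydride intramolecularly to the β-face of the C6 ketone, giving the 6α-alcohol (anti to the 4β-hydroxyl), while the C10 ketone, which has no free β-hydroxyl, is not reduced by this reagent.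

Step 19
Reactants: 25 2α-acetoxy-4β,6α-dihydroxy-5αH,8αH-daucan-10-one
Product: 26 2α-acetoxy-4β-hydroxy-6α-(4-methoxybenzoyloxy)-5αH,8αH-daucan-10-one
Conditions: 4-methoxybenzoyl chloride, Et3N, DMAP, CH2Cl2, rt
Reagents that add atoms: 4-methoxybenzoyl chloride, COc1ccc(C(Cl)=O)cc1
Why: DMAP-catalysed acylation of the secondary C6 alcohol with the acid chloride should leave the tertiary alcohol free.

Step 20
Reactants: 26 2α-acetoxy-4β-hydroxy-6α-(4-methoxybenzoyloxy)-5αH,8αH-daucan-10-one
Product: 27 2α-acetoxy-4β-hydroxy-6α-(4-methoxybenzoyloxy)-5αH-dauc-8-en-10-one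
Conditions: IBX, DMSO/fluorobenzene, 65 °C
Reagents that add atoms: none
Why: IBX dehydrogenation of the ketone through its enol: only C9 can enolise because C1 is quaternary, so the C8=C9 enone should form regioselectively and the C8 stereocentre is removed.

Step 21
Reactants: 27 2α-acetoxy-4β-hydroxy-6α-(4-methoxybenzoyloxy)-5αH-dauc-8-en-10-one
Product: 28 2α-acetoxy-6α-(4-methoxybenzoyloxy)-5αH-dauc-8-ene-4β,10β-diol (CNP0261832.1)
Conditions: NaBH4, CeCl3·7H2O, MeOH, −78 °C
Reagents that add atoms: none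
Why: Luche reduction: the cerium-activated enone should undergo 1,2-attack by hydride from the α-face, anti to the axial C1 methyl group on the neighbouring carbon, giving the 10β-allylic alcohol; the esters survive at low temperature.

**Compound list**

1 | (2S)-2-hydroxy-3-methylbutanoic acid | CC(C)[C@H](O)C(=O)O | starting material
2 | (2S,5S)-2-tert-butyl-5-(propan-2-yl)-1,3-dioxolan-4-one | CC(C)[C@@H]1O[C@H](C(C)(C)C)OC1=O | intermediate
3 | lithium (2S)-2-tert-butyl-5-(propan-2-yl)-1,3-dioxol-4-olate (lithium enolate of 2) | CC(C)C1=C(O[Li])O[C@@H](C(C)(C)C)O1 | intermediate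
4 | (2S,5S)-2-tert-butyl-5-(propan-2-yl)-5-(prop-2-en-1-yl)-1,3-dioxolan-4-one | C=CC[C@@]1(C(C)C)O[C@H](C(C)(C)C)OC1=O | intermediate
5 | (2S)-2-(propan-2-yl)pent-4-ene-1,2-diol | OC[C@@](O)(C(C)C)CC=C | intermediate
6 | (2S)-2-hydroxy-2-(propan-2-yl)pent-4-en-1-yl 4-methylbenzenesulfonate (present as its sodium alkoxide) | Cc1ccc(S(=O)(=O)OC[C@@](O)(C(C)C)CC=C)cc1 | intermediate
7 | (2S)-2-(propan-2-yl)-2-(prop-2-en-1-yl)oxirane | C=CC[C@]1(C(C)C)CO1 | intermediate
8 | (2S)-but-3-yn-2-ol | C#C[C@H](C)O | starting material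
9 | (5S)-4,5-dimethyl-2,5-dihydro-1,2-oxamagnesole (cyclic (Z)-alkenylmagnesium alkoxide) | C[C@@H]1O[Mg]C=C1C | intermediate
10 | (2S,3Z)-4-iodo-3-methylbut-3-en-2-ol | I/C=C(C)\[C@H](C)O | intermediate
11 | 1-({[(2S,3Z)-4-iodo-3-methylbut-3-en-2-yl]oxy}methyl)-4-methoxybenzene | I/C=C(C)\[C@H](C)OCc1ccc(OC)cc1 | intermediate
12 | [(1Z,3S)-3-[(4-methoxyphenyl)methoxy]-2-methylbut-1-en-1-yl]lithium | [Li]/C=C(C)\[C@H](C)OCc1ccc(OC)cc1 | intermediate
13 | (4R,6Z,8S)-8-[(4-methoxyphenyl)methoxy]-7-methyl-4-(propan-2-yl)nona-1,6-dien-4-ol | C=CC[C@](O)(C(C)C)C/C=C(C)\[C@H](C)OCc1ccc(OC)cc1 | intermediate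
14 | triethyl{[(4R,6Z,8S)-8-[(4-methoxyphenyl)methoxy]-7-methyl-4-(propan-2-yl)nona-1,6-dien-4-yl]oxy}silane | C=CC[C@](O[Si](CC)(CC)CC)(C(C)C)C/C=C(C)\[C@H](C)OCc1ccc(OC)cc1 | intermediate
15 | (2S,3Z,6R)-3-methyl-6-(propan-2-yl)-6-[(triethylsilyl)oxy]nona-3,8-dien-2-ol | C=CC[C@](O[Si](CC)(CC)CC)(C(C)C)C/C=C(C)\[C@H](C)O | intermediate
16 | (1S)-1-[(2R,3S)-2-methyl-3-{(2R)-2-(propan-2-yl)-2-[(triethylsilyl)oxy]pent-4-en-1-yl}oxiran-2-yl]ethan-1-ol | C=CC[C@](O[Si](CC)(CC)CC)(C(C)C)C[C@@H]1O[C@]1(C)[C@H](C)O | intermediate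
17 | secondary ozonide of 16 (3-substituted 1,2,4-trioxolane; ring carbon unassigned) | C1OC(C[C@](O[Si](CC)(CC)CC)(C(C)C)C[C@@H]2O[C@]2(C)[C@H](C)O)OO1 | intermediate
18 | (3S)-3-{[(2S,3R)-3-[(1S)-1-hydroxyethyl]-3-methyloxiran-2-yl]methyl}-4-methyl-3-[(triethylsilyl)oxy]pentanal | O=CC[C@](O[Si](CC)(CC)CC)(C(C)C)C[C@@H]1O[C@]1(C)[C@H](C)O | intermediate
19 | (2E,4RS,6R)-6-{[(2S,3R)-3-[(1S)-1-hydroxyethyl]-3-methyloxiran-2-yl]methyl}-7-methyl-6-[(triethylsilyl)oxy]oct-2-en-4-ol | C/C=C/C(O)C[C@](O[Si](CC)(CC)CC)(C(C)C)C[C@@H]1O[C@]1(C)[C@H](C)O | intermediate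
20 | (2E,6S)-6-{[(2S,3S)-3-acetyl-3-methyloxiran-2-yl]methyl}-7-methyl-6-[(triethylsilyl)oxy]oct-2-en-4-one | C/C=C/C(=O)C[C@](O[Si](CC)(CC)CC)(C(C)C)C[C@@H]1O[C@]1(C)C(C)=O | intermediate
21 | (2E,4Z,6R)-7-methyl-6-{[(2S,3S)-3-methyl-3-{1-[(triethylsilyl)oxy]ethenyl}oxiran-2-yl]methyl}-4,6-bis[(triethylsilyl)oxy]octa-2,4-diene | C/C=C/C(O[Si](CC)(CC)CC)=C/[C@](O[Si](CC)(CC)CC)(C(C)C)C[C@@H]1O[C@]1(C)C(=C)O[Si](CC)(CC)CC | intermediate
22 | 2α,4β,6-tris(triethylsilyloxy)-5αH,8αH-dauc-6-en-10-one (trans-fused; C1 and C8 methyl groups β) | CC[Si](CC)(CC)OC1=C[C@H](C)CC(=O)[C@@]2(C)[C@@H](O[Si](CC)(CC)CC)C[C@@](O[Si](CC)(CC)CC)(C(C)C)[C@H]12 | intermediate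
23 | 2α,4β-dihydroxy-5αH,8αH-daucane-6,10-dione | O=C1C[C@H](C)CC(=O)[C@@]2(C)[C@@H](O)C[C@@](O)(C(C)C)[C@H]12 | intermediate
24 | 2α-acetoxy-4β-hydroxy-5αH,8αH-daucane-6,10-dione | O=C1C[C@H](C)CC(=O)[C@@]2(C)[C@@H](OC(C)=O)C[C@@](O)(C(C)C)[C@H]12 | intermediate
25 | 2α-acetoxy-4β,6α-dihydroxy-5αH,8αH-daucan-10-one | O[C@H]1C[C@H](C)CC(=O)[C@@]2(C)[C@@H](OC(C)=O)C[C@@](O)(C(C)C)[C@H]12 | intermediate
26 | 2α-acetoxy-4β-hydroxy-6α-(4-methoxybenzoyloxy)-5αH,8αH-daucan-10-one | COc1ccc(C(=O)O[C@H]2C[C@H](C)CC(=O)[C@@]3(C)[C@@H](OC(C)=O)C[C@@](O)(C(C)C)[C@H]23)cc1 | intermediate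
27 | 2α-acetoxy-4β-hydroxy-6α-(4-methoxybenzoyloxy)-5αH-dauc-8-en-10-one | COc1ccc(C(=O)O[C@H]2CC(C)=CC(=O)[C@@]3(C)[C@@H](OC(C)=O)C[C@@](O)(C(C)C)[C@H]23)cc1 | intermediate
28 | 2α-acetoxy-6α-(4-methoxybenzoyloxy)-5αH-dauc-8-ene-4β,10β-diol (CNP0261832.1) | COc1ccc(C(=O)O[C@H]2CC(C)=C[C@H](O)[C@@]3(C)[C@@H](OC(C)=O)C[C@@](O)(C(C)C)[C@H]23)cc1 | target

**Step count and risk**

Total step count: 21. Longest linear sequence: 19 steps (steps 1–4 and 7–21).

Steps most likely to fail:

Step 15 (proposed new method). After the first bond the silyloxyallyl cation may be captured at C6 instead of C8 (five-membered closure), or may lose its silyl group before the second bond forms, or the diene face that attacks C1 may be poorly controlled (cis fusion). The fallback uses known reactions and makes the two bonds one after the other; it sets out from 19 and comes back at 24. MnO2 in CH2Cl2 oxidises only the allylic alcohol of 19 to hydroxy enone F1. TESOTf/Et3N silylates the remaining alcohol and turns the enone into the (Z)-silyloxydiene, tris(silyl) ether F2. BF3·OEt2 (CH2Cl2, −78 °C) promotes a Mukaiyama-type cyclisation of the enol-silane carbon C5 onto the tertiary epoxide carbon C1 with inversion, giving cyclopentyl enone F3 with a free C2 hydroxyl. Ac2O/DMAP gives acetate F4, HF·pyridine removes both silyl ethers to give diol F5, and Dess–Martin oxidation gives methyl ketone F6. An intramolecular Michael addition of the methyl ketone to the enone (pyrrolidinium acetate, or DBU in MeCN) then closes the seven-membered ring and delivers 24, possibly as a C8 epimer mixture that step 20 levels.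

Step 7. Lewis-acid-induced rearrangement of the 2,2-disubstituted epoxide to an aldehyde may compete, or attack of the hindered alkenyllithium at the neopentyl-type CH2 may be too slow. The fallback sets out from 7 and 8 and comes back at 13; it uses the smaller alkynyl nucleophile and builds the trisubstituted alkene afterwards. 8 is converted (NaH, 4-methoxybenzyl chloride) into propargylic ether F7. Its lithium acetylide (n-BuLi) opens 7 in the presence of BF3·OEt2 to give homopropargylic alcohol F8. Syn-hydrostannation (Bu3SnH, PdCl2(PPh3)2 cat.), which should place tin on the carbon next to the ether-bearing carbon, gives alkenylstannane F9. Iododestannylation (I2) with retention gives alkenyl iodide F10, and Negishi coupling with MeZnCl and Pd(PPh3)4 (retention) installs the methyl group to give 13.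

Step 20. Dehydrogenation of the hindered ketone may stay incomplete, or oxidation may continue at the allylic positions. The fallback sets out from 26 and comes back at 27; it replaces direct dehydrogenation by a Saegusa–Ito oxidation. TMSOTf/Et3N converts 26 into bis(trimethylsilyl) compound F11 (the C9=C10 enol silane, the only one possible, and the C4 silyl ether). Pd(OAc)2 in MeCN gives enone silyl ether F12, and aqueous citric acid in MeOH removes the tertiary trimethylsilyl ether to give 27.

Further compounds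

F1 | step 15 | (2E,6S)-6-{[(2S,3R)-3-[(1S)-1-hydroxyethyl]-3-methyloxiran-2-yl]methyl}-7-methyl-6-[(triethylsilyl)oxy]oct-2-en-4-one | C/C=C/C(=O)C[C@](O[Si](CC)(CC)CC)(C(C)C)C[C@@H]1O[C@]1(C)[C@H](C)O
F2 | step 15 | tris(triethylsilyl) derivative of F1: secondary silyl ether and (2E,4Z)-4-silyloxydiene | C/C=C/C(O[Si](CC)(CC)CC)=C/[C@](O[Si](CC)(CC)CC)(C(C)C)C[C@@H]1O[C@]1(C)[C@H](C)O[Si](CC)(CC)CC
F3 | step 15 | (7E,10S)-2α-hydroxy-4β,10-bis(triethylsilyloxy)-8,9-seco-5αH-dauc-7-en-6-one | C[C@H](O[Si](CC)(CC)CC)[C@@]1(C)[C@@H](O)C[C@@](O[Si](CC)(CC)CC)(C(C)C)[C@@H]1C(=O)/C=C/C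
F4 | step 15 | (7E,10S)-2α-acetoxy-4β,10-bis(triethylsilyloxy)-8,9-seco-5αH-dauc-7-en-6-one | C[C@H](O[Si](CC)(CC)CC)[C@@]1(C)[C@@H](OC(C)=O)C[C@@](O[Si](CC)(CC)CC)(C(C)C)[C@@H]1C(=O)/C=C/C
F5 | step 15 | (7E,10S)-2α-acetoxy-4β,10-dihydroxy-8,9-seco-5αH-dauc-7-en-6-one | C[C@H](O)[C@@]1(C)[C@@H](OC(C)=O)C[C@@](O)(C(C)C)[C@@H]1C(=O)/C=C/C
F6 | step 15 | (7E)-2α-acetoxy-4β-hydroxy-8,9-seco-5αH-dauc-7-ene-6,10-dione | CC(=O)[C@@]1(C)[C@@H](OC(C)=O)C[C@@](O)(C(C)C)[C@@H]1C(=O)/C=C/C
F7 | step 7 | 1-({[(2S)-but-3-yn-2-yl]oxy}methyl)-4-methoxybenzene | C#C[C@H](C)OCc1ccc(OC)cc1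
F8 | step 7 | (4R,8S)-8-[(4-methoxyphenyl)methoxy]-4-(propan-2-yl)non-1-en-6-yn-4-ol | C=CC[C@](O)(C(C)C)CC#C[C@H](C)OCc1ccc(OC)cc1
F9 | step 7 | (4R,6E,8S)-8-[(4-methoxyphenyl)methoxy]-4-(propan-2-yl)-7-(tributylstannyl)nona-1,6-dien-4-ol | C=CC[C@](O)(C(C)C)C/C=C(\[C@H](C)OCc1ccc(OC)cc1)[Sn](CCCC)(CCCC)CCCC
F10 | step 7 | (4R,6E,8S)-7-iodo-8-[(4-methoxyphenyl)methoxy]-4-(propan-2-yl)nona-1,6-dien-4-ol | C=CC[C@](O)(C(C)C)C/C=C(I)\[C@H](C)OCc1ccc(OC)cc1
F11 | step 20 | 2α-acetoxy-6α-(4-methoxybenzoyloxy)-4β,10-bis(trimethylsilyloxy)-5αH,8αH-dauc-9-ene | COc1ccc(C(=O)O[C@H]2C[C@H](C)C=C(O[Si](C)(C)C)[C@@]3(C)[C@@H](OC(C)=O)C[C@@](O[Si](C)(C)C)(C(C)C)[C@H]23)cc1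
F12 | step 20 | 2α-acetoxy-6α-(4-methoxybenzoyloxy)-4β-(trimethylsilyloxy)-5αH-dauc-8-en-10-one | COc1ccc(C(=O)O[C@H]2CC(C)=CC(=O)[C@@]3(C)[C@@H](OC(C)=O)C[C@@](O[Si](C)(C)C)(C(C)C)[C@H]23)cc1
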